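**Retrosynthetic overview**

1. Target 11 comes from its B1 pivalate 10 by ester cleavage.
2. Feature: with each unit numbered as 8-methoxy-1-naphthol (C1 hydroxyl, C8 methoxyl), units A and D are identical. Each is bonded through its C4 to ring B (A4–B2, D4–B4) and carries hydrogen at C2 and C3. The phenolic ring of each can therefore be cut at C2–C3 and C4–C4a into an ethynyl group on B (C3, C4) and a 2-methoxyphenacyl unit (C1, C2, C4a to C8a, methoxyl).
3. 10 is disconnected to diyne 6 and two molecules of bromoketone 7 by a two-directional photoredox radical [4+2] benzannulation.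
4. 6 comes from dibromide 3 by twofold Sonogashira coupling with 4 and desilylation; 3 comes from 8-methoxynaphthalen-1-ol 1 by 2,4-dibromination and pivaloylation.
5. Ring order: the naphthalene of B is bought with 1, the methoxy-bearing rings of A and D come with 7, and the two phenolic rings of A and D are formed last, together, in step 5.

Key step: step 5

Assumption: the biaryl axes A4–B2 and B4–D4 carry no descriptors in the target and are taken as not configurationally fixed, so no axial selectivity is sought.

**Route**

Step 1
Reactants: 1 8-methoxynaphthalen-1-ol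
Product: 2 2,4-dibromo-8-methoxynaphthalen-1-ol
Conditions: NBS (2.05 equiv), MeCN, −10 °C to rt, dark
Reagents that add atoms: N-bromosuccinimide, O=C1CCC(=O)N1Br
Why: Electrophilic aromatic bromination; the free hydroxyl, hydrogen-bonded to the peri methoxyl, makes C4 (para) and then C2 (ortho) of the phenolic ring the most nucleophilic sites, as in the 2,4-dibromination of 1-naphthol, while C5 and C7 of the anisole ring are less activated and C5 becomes peri-shielded after the first bromination.

Step 2
Reactants: 2 2,4-dibromo-8-methoxynaphthalen-1-ol
Product: 3 2,4-dibromo-8-methoxynaphthalen-1-yl pivalate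
Conditions: NaH (1.2 equiv), THF, 0 °C; PivCl (1.3 equiv), 0 °C to rt
Reagents that add atoms: pivaloyl chloride, CC(C)(C)C(=O)Cl
Why: O-Acylation of a sodium naphthoxide with an acid chloride, which is irreversible and should proceed although the oxygen is flanked by bromine and the peri methoxyl.

Step 3
Reactants: 3 2,4-dibromo-8-methoxynaphthalen-1-yl pivalate; 4 trimethylsilylacetylene (3 equiv)
Product: 5 8-methoxy-2,4-bis[(trimethylsilyl)ethynyl]naphthalen-1-yl pivalate
Conditions: Pd(PhCN)2Cl2 (6 mol %), [HP(t-Bu)3]BF4 (12 mol %), CuI (4 mol %), i-Pr2NH (3 equiv), dioxane, 25 to 45 °C, Ar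
Reagents that add atoms: none
Why: Twofold Sonogashira coupling; the bulky electron-rich phosphine lets zerovalent palladium insert into both electron-rich C–Br bonds near room temperature, so the aryl pivalate is not exposed to hot amine.

Step 4
Reactants: 5 8-methoxy-2,4-bis[(trimethylsilyl)ethynyl]naphthalen-1-yl pivalate
Product: 6 2,4-diethynyl-8-methoxynaphthalen-1-yl pivalate
Conditions: TBAF (2.4 equiv), AcOH (2.4 equiv), THF, 0 °C to rt
Reagents that add atoms: none
Why: Fluoride-induced protodesilylation of alkynylsilanes; the acetic acid buffer keeps the medium non-basic, so the ester ortho to the alkyne is neither cleaved nor able to cyclize onto the triple bond through a free naphthoxide.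

Step 5
Reactants: 6 2,4-diethynyl-8-methoxynaphthalen-1-yl pivalate; 7 2-bromo-1-(2-methoxyphenyl)ethan-1-one (2 equiv consumed, 4 equiv used)
Product: 10 2,4-bis(4-hydroxy-5-methoxynaphthalen-1-yl)-8-methoxynaphthalen-1-yl pivalate, via ring D monoannulation product 8 (not isolated), via ring A monoannulation product 9 (not isolated)
Conditions: fac-Ir(ppy)3 (2 mol %), 7 (4 equiv, two portions), 2,6-lutidine (4 equiv), degassed DMF (0.05 M), 450 nm LEDs, 25 °C, Ar
Reagents that add atoms: none
Why: Proposed new method: photoexcited fac-Ir(ppy)3 (trivalent iridium) transfers an electron to 7, whose C–Br bond breaks to give an electrophilic 2-methoxyphenacyl radical; this adds to the terminal carbon of an ethynyl group, the linear vinyl radical conjugated with ring B attacks the hydrogen-bearing ortho carbon of its own benzoyl ring, the cyclohexadienyl radical is oxidized by tetravalent iridium (or by 7 in a chain), and proton loss plus enolization give the naphthol, the cycle then repeating on the remaining alkyne of 8 or 9. The closest known reaction type is the visible-light [4+2] benzannulation of 2-bromo-1,3-dicarbonyl compounds with aryl alkynes to 1-naphthols; new here are the α-bromoketone without a second carbonyl group and the twofold use on one diyne. The phenolic rings of A and D are each closed in the six-membered ortho mode of homolytic aromatic substitution (bond A4–A4a or D4–D4a) after the intermolecular bond A2–A3 or D2–D3 has formed. No stereocenter arises. Three selectivities are needed: addition at the terminal alkyne carbon, which the aryl-stabilized vinyl radical ensures; closure on C6 of the benzoyl ring and not on its methoxy-bearing C2, which the methoxyl enforces by occupying that carbon, so that it ends peri to the new hydroxyl; and no quenching of the vinyl radical beside B1 by internal hydrogen transfer, which the pivalate ensures because its nearest C–H bonds stand in a 1,7 relationship, whereas a methyl or benzyl ether would offer a 1,5 transfer. The hydroxyl groups set free are tied up by hydrogen bonds to their peri methoxyl groups and to DMF, which should slow hydrogen abstraction from them by the carbon radicals.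

Step 6
Reactants: 10 2,4-bis(4-hydroxy-5-methoxynaphthalen-1-yl)-8-methoxynaphthalen-1-yl pivalate
Product: 11 2,4-bis(4-hydroxy-5-methoxynaphthalen-1-yl)-8-methoxynaphthalen-1-ol
Conditions: NaOMe (6 equiv), degassed MeOH/THF, 40 °C, Ar; then degassed 1 M HCl, 0 °C
Reagents that add atoms: none
Why: Transesterification of an aryl ester by methoxide, driven by the good naphthoxide leaving group; oxygen is excluded because the trinaphthoxide is easily oxidized, and the methyl ethers are inert.

**Compound list**

1 | 8-methoxynaphthalen-1-ol | COc1cccc2cccc(O)c12 | starting material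
2 | 2,4-dibromo-8-methoxynaphthalen-1-ol | COc1cccc2c(Br)cc(Br)c(O)c12 | intermediate
3 | 2,4-dibromo-8-methoxynaphthalen-1-yl pivalate | COc1cccc2c(Br)cc(Br)c(OC(=O)C(C)(C)C)c12 | intermediate
4 | trimethylsilylacetylene (ethynyltrimethylsilane) | C#C[Si](C)(C)C | starting material
5 | 8-methoxy-2,4-bis[(trimethylsilyl)ethynyl]naphthalen-1-yl pivalate | COc1cccc2c(C#C[Si](C)(C)C)cc(C#C[Si](C)(C)C)c(OC(=O)C(C)(C)C)c12 | intermediate
6 | 2,4-diethynyl-8-methoxynaphthalen-1-yl pivalate | COc1cccc2c(C#C)cc(C#C)c(OC(=O)C(C)(C)C)c12 | intermediate
7 | 2-bromo-1-(2-methoxyphenyl)ethan-1-one | COc1ccccc1C(=O)CBr | starting material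
8 | 2-ethynyl-4-(4-hydroxy-5-methoxynaphthalen-1-yl)-8-methoxynaphthalen-1-yl pivalate (ring D formed, B2 alkyne left) | COc1cccc2c(-c3ccc(O)c4c(OC)cccc34)cc(C#C)c(OC(=O)C(C)(C)C)c12 | intermediate
9 | 4-ethynyl-2-(4-hydroxy-5-methoxynaphthalen-1-yl)-8-methoxynaphthalen-1-yl pivalate (ring A formed, B4 alkyne left) | COc1cccc2c(C#C)cc(-c3ccc(O)c4c(OC)cccc34)c(OC(=O)C(C)(C)C)c12 | intermediate
10 | 2,4-bis(4-hydroxy-5-methoxynaphthalen-1-yl)-8-methoxynaphthalen-1-yl pivalate | COc1cccc2c(-c3cc(-c4ccc(O)c5c(OC)cccc45)c4cccc(OC)c4c3OC(=O)C(C)(C)C)ccc(O)c12 | intermediate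
11 | 2,4-bis(4-hydroxy-5-methoxynaphthalen-1-yl)-8-methoxynaphthalen-1-ol | COc1cccc2c(-c3cc(-c4ccc(O)c5c(OC)cccc45)c4cccc(OC)c4c3O)ccc(O)c12 | target

**Step count**

Total steps: 6. Longest linear sequence: 6 (1 to 2 to 3 to 5 to 6 to 10 to 11).

**Steps most likely to fail**

Step 5 (proposed new method). The phenacyl radical, lacking a second carbonyl group, may be reduced or dimerize faster than it adds to the alkyne. The first-formed naphthol may also be attacked by the carbon radicals, through hydrogen abstraction from O–H or addition to its electron-rich ring, so that the second annulation stalls or the catalyst is quenched. The fallback uses known cross-coupling chemistry, sets out from 1 and 3, and returns to the route at 11. Compound 1 is monobrominated para to the hydroxyl (NBS, 1.0 equiv, MeCN, −10 °C) to 4-bromo-8-methoxynaphthalen-1-ol F1. This is acylated (NaH, PivCl, THF) to 4-bromo-8-methoxynaphthalen-1-yl pivalate F2 and borylated under Miyaura conditions (Pd(dppf)Cl2, B2pin2, KOAc, dioxane, 90 °C) to 8-methoxy-4-(4,4,5,5-tetramethyl-1,3,2-dioxaborolan-2-yl)naphthalen-1-yl pivalate F3. Twofold Suzuki–Miyaura coupling of dibromide 3 with F3 (2.5 equiv; Pd(OAc)2, SPhos, K3PO4, toluene/H2O, 90 °C) should give 8-methoxy-2,4-bis(5-methoxy-4-pivaloyloxynaphthalen-1-yl)naphthalen-1-yl pivalate F4. Excess NaOMe under the conditions of step 6 then removes all three esters and gives 11.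

Step 3. Oxidative addition into the C2–Br bond, flanked by the pivalate, may stall after the first coupling while copper-mediated homocoupling drains 4. Forcing the reaction invites aminolysis of the ester and cyclization of the liberated ortho-alkynyl naphthol to a naphthofuran. The fallback sets out from 1 and returns at 5. Compound 1 is diiodinated (N-iodosuccinimide, 2.1 equiv, MeCN, 0 °C) to 2,4-diiodo-8-methoxynaphthalen-1-ol F5 and acylated (NaH, PivCl, THF) to 2,4-diiodo-8-methoxynaphthalen-1-yl pivalate F6. The two C–I bonds should couple with 4 at 25 °C under the simplest conditions (Pd(PPh3)2Cl2, CuI, Et3N, THF) to give 5.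

Step 6. Methanolysis of the pivalate, shielded by the B2 aryl group and the peri methoxyl, may be slow. Prolonged warming of the trinaphthoxide would then allow traces of oxygen to cause oxidative coupling or quinone formation. The fallback sets out from 10 and returns at 11. The ester is cleaved reductively with i-Bu2AlH (6 equiv, CH2Cl2, −78 to 0 °C, then aqueous Rochelle salt), so the product is never held as a free naphthoxide in a protic base; no new intermediate is formed.

**Further compounds**

F1 | step 5 | 4-bromo-8-methoxynaphthalen-1-ol | COc1cccc2c(Br)ccc(O)c12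
F2 | step 5 | 4-bromo-8-methoxynaphthalen-1-yl pivalate | COc1cccc2c(Br)ccc(OC(=O)C(C)(C)C)c12
F3 | step 5 | 8-methoxy-4-(4,4,5,5-tetramethyl-1,3,2-dioxaborolan-2-yl)naphthalen-1-yl pivalate | COc1cccc2c(B3OC(C)(C)C(C)(C)O3)ccc(OC(=O)C(C)(C)C)c12
F4 | step 5 | 8-methoxy-2,4-bis(5-methoxy-4-pivaloyloxynaphthalen-1-yl)naphthalen-1-yl pivalate | COc1cccc2c(-c3cc(-c4ccc(OC(=O)C(C)(C)C)c5c(OC)cccc45)c4cccc(OC)c4c3OC(=O)C(C)(C)C)ccc(OC(=O)C(C)(C)C)c12
F5 | step 3 | 2,4-diiodo-8-methoxynaphthalen-1-ol | COc1cccc2c(I)cc(I)c(O)c12
F6 | step 3 | 2,4-diiodo-8-methoxynaphthalen-1-yl pivalate | COc1cccc2c(I)cc(I)c(OC(=O)C(C)(C)C)c12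
F0 | step 6 | none | none
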